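The dihydropyran ring is cut across O1–C2 and C3–C4. The unit O1–C8a–C4a–C4 of the chroman, whose C4 is an unsubstituted methylene, is read as an o-quinone methide heterodiene, and the trans C2-aryl/C3-oxygen pair as the trace of an E alkene that carries boron at the future C3. One acid-catalysed oxa-[4+2] cycloaddition should therefore form both bonds, close the pyran ring and set C2 and C3, the chiral acid deciding the absolute sense. Its precursors are a salicyl alcohol that already holds the bibenzyl side chain and the 7-methoxy group, and an (E)-styryl pinacol boronate from O-benzylvanillin; C–B is later oxidised to C–OH with retention.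

Key step: step 7

Assumption: phosphonate 1 is purchased (otherwise one Arbuzov step from 3,5-dimethoxybenzyl bromide and triethyl phosphite precedes step 1), and the catalyst antipode that leads to the (2S,3S) boronate is taken from a screen, because the sense of induction cannot be predicted.

Step 1
Reactants: 1 diethyl (3,5-dimethoxybenzyl)phosphonate; 2 3-(benzyloxy)benzaldehyde
Product: 3 (E)-1-{2-[3-(benzyloxy)phenyl]ethenyl}-3,5-dimethoxybenzene
Conditions: KOtBu, THF, 0 °C → rt
Reagents that add atoms: none
Why: Horner–Wadsworth–Emmons olefination of a non-enolisable aryl aldehyde with a benzylic phosphonate anion should give the stilbene, mainly E, and the geometry is of no consequence because the alkene is saturated next.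

Step 2
Reactants: 3 (E)-1-{2-[3-(benzyloxy)phenyl]ethenyl}-3,5-dimethoxybenzene
Product: 4 1-{2-[3-(benzyloxy)phenyl]ethyl}-3,5-dimethoxybenzene
Conditions: TsNHNH2 (excess), NaOAc, DME/H2O, reflux
Reagents that add atoms: none
Why: Diimide reduction: HN=NH released from the sulfonyl hydrazide should pass two hydrogens to the C=C through a cyclic transition state and, unlike palladium-catalysed hydrogenation, cannot cleave the aryl benzyl ether.

Step 3
Reactants: 4 1-{2-[3-(benzyloxy)phenyl]ethyl}-3,5-dimethoxybenzene
Product: 6 2-{2-[3-(benzyloxy)phenyl]ethyl}-4,6-dimethoxybenzaldehyde, via aryl iminium chloride 5 (not isolated)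
Conditions: POCl3, DMF, 0 → 60 °C; then ice-water
Reagents that add atoms: N,N-dimethylformamide, CN(C)C=O (formyl carbon); water, O (formyl oxygen)
Why: Vilsmeier–Haack formylation: the weak chloroiminium electrophile should attack only the doubly activated 1,3-dimethoxyarene ring, at the position next to the side chain (para to one methoxy group, ortho to the other) as is usual for 3,5-dimethoxyalkylbenzenes, and hydrolysis of the iminium salt releases the aldehyde.

Step 4
Reactants: 6 2-{2-[3-(benzyloxy)phenyl]ethyl}-4,6-dimethoxybenzaldehyde
Product: 7 2-{2-[3-(benzyloxy)phenyl]ethyl}-6-hydroxy-4-methoxybenzaldehyde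
Conditions: MgI2·OEt2, toluene/Et2O, 70 °C; then 1 M HCl
Reagents that add atoms: none
Why: Chelation-controlled ortho-demethylation: magnesium bridges the formyl oxygen and the neighbouring methoxy oxygen, so iodide should remove only that methyl group by SN2, while the para methoxy group and the distant benzyl ether, which cannot chelate, stay intact.

Step 5
Reactants: 7 2-{2-[3-(benzyloxy)phenyl]ethyl}-6-hydroxy-4-methoxybenzaldehyde
Product: 8 3-{2-[3-(benzyloxy)phenyl]ethyl}-2-(hydroxymethyl)-5-methoxyphenol
Conditions: NaBH4, THF/MeOH, 0 °C; pH 7 buffer work-up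
Reagents that add atoms: none
Why: Borohydride reduction of the aldehyde to the primary alcohol; low temperature and a neutral work-up should keep the electron-rich salicyl alcohol from ionising to the quinone methide, and it is dried azeotropically and used promptly.

Step 6
Reactants: 9 4-(benzyloxy)-3-methoxybenzaldehyde (O-benzylvanillin); 10 bis[(pinacolato)boryl]methane
Product: 11 (E)-2-{2-[4-(benzyloxy)-3-methoxyphenyl]ethenyl}-4,4,5,5-tetramethyl-1,3,2-dioxaborolane
Conditions: TMPH, n-BuLi, THF, 0 °C; then 9, −78 °C → rt; H2O quench
Reagents that add atoms: none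
Why: Boron–Wittig olefination: lithiated bis(boryl)methane adds to the aldehyde and the β-alkoxide eliminates with one boryl group, the aryl group lying anti to the remaining boronate, which should give the E alkenylboronate.

Step 7
Reactants: 8 3-{2-[3-(benzyloxy)phenyl]ethyl}-2-(hydroxymethyl)-5-methoxyphenol; 11 (E)-2-{2-[4-(benzyloxy)-3-methoxyphenyl]ethenyl}-4,4,5,5-tetramethyl-1,3,2-dioxaborolane
Product: 13 (2S,3S)-2-[4-(benzyloxy)-3-methoxyphenyl]-5-{2-[3-(benzyloxy)phenyl]ethyl}-7-methoxy-3-(4,4,5,5-tetramethyl-1,3,2-dioxaborolan-2-yl)chroman, via o-quinone methide 12 (not isolated)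
Conditions: TRIP-type chiral phosphoric acid or its N-triflylphosphoramide (10 mol %), 11 (2.5 equiv), 5 Å MS, toluene, 0 °C → rt, 8 added over 6 h
Reagents that add atoms: none
Why: Proposed new method: the chiral acid protonates the benzylic hydroxyl of 8, water leaves with the help of the ortho hydroxyl and the para methoxy group, and the resulting o-quinone methide 12 stays hydrogen-bonded to the chiral phosphate while the electron-rich alkene of 11 adds in an inverse-electron-demand oxa-Diels–Alder reaction, its boron-bearing carbon bonding to the methide carbon (C3–C4) and the carbonyl oxygen to the benzylic carbon (O1–C2). The closest known reaction type is the chiral phosphoric acid catalysed [4+2] cycloaddition of o-quinone methides, generated in situ from o-hydroxybenzyl alcohols, with electron-rich styrenes to give 2-arylchromans; an alkenylboronate as the 2π partner and enantiocontrol at a methide that carries no substituent are the untested parts. The dihydropyran ring is closed by the cycloaddition itself, concerted and asynchronous (C–C ahead of C–O), or at the stepwise limit by 6-endo capture of the benzylic cation by the phenol oxygen inside the ion pair. The relative configuration of C2 and C3 is fixed by suprafacial addition to the E alkene (aryl and boron trans, which is also the diequatorial arrangement a stepwise closure would prefer), and the absolute configuration by the catalyst, whose 3,3′-aryl groups must shield one face of the alkene as it approaches the bound methide. Regioselectivity (boron at C3) is needed and is secured by the p-alkoxyaryl group and the C–B σ bond, which both stabilise positive charge at C2; chemoselectivity for the alkene over the nucleophilic arene of a second molecule of 8 is needed too and is secured by slow addition of 8 to an excess of 11.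

Step 8
Reactants: 13 (2S,3S)-2-[4-(benzyloxy)-3-methoxyphenyl]-5-{2-[3-(benzyloxy)phenyl]ethyl}-7-methoxy-3-(4,4,5,5-tetramethyl-1,3,2-dioxaborolan-2-yl)chroman
Product: 14 (2R,3S)-2-[4-(benzyloxy)-3-methoxyphenyl]-5-{2-[3-(benzyloxy)phenyl]ethyl}-7-methoxychroman-3-ol
Conditions: NaBO3·4H2O, THF/H2O, rt
Reagents that add atoms: sodium perborate tetrahydrate, [Na+].[Na+].O[B-]1(O)OO[B-](O)(O)OO1 (the C3 oxygen)
Why: Oxidation of a secondary alkylboronate: peroxide attack at boron and 1,2-shift of C3 from boron to oxygen proceed with retention, so C3 stays S and the trans relationship is kept; C2 is unchanged in space and is named R only because C3, now bearing oxygen, outranks the aryl carbon.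

Step 9
Reactants: 14 (2R,3S)-2-[4-(benzyloxy)-3-methoxyphenyl]-5-{2-[3-(benzyloxy)phenyl]ethyl}-7-methoxychroman-3-ol
Product: 15 shanciol B
Conditions: H2 (1 atm), 10% Pd/C, EtOAc/MeOH, rt
Reagents that add atoms: none
Why: Catalytic hydrogenolysis should cleave the two aryl benzyl ethers much faster than the cyclic benzylic C2–O1 aryl ether, as in the debenzylation of O-benzylated catechins, and no stereocentre is touched.

Compound list
1 | diethyl (3,5-dimethoxybenzyl)phosphonate | CCOP(=O)(Cc1cc(OC)cc(OC)c1)OCC | starting material
2 | 3-(benzyloxy)benzaldehyde | O=Cc1cccc(OCc2ccccc2)c1 | starting material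
3 | (E)-1-{2-[3-(benzyloxy)phenyl]ethenyl}-3,5-dimethoxybenzene | COc1cc(/C=C/c2cccc(OCc3ccccc3)c2)cc(OC)c1 | intermediate
4 | 1-{2-[3-(benzyloxy)phenyl]ethyl}-3,5-dimethoxybenzene | COc1cc(CCc2cccc(OCc3ccccc3)c2)cc(OC)c1 | intermediate
5 | N-[(2-{2-[3-(benzyloxy)phenyl]ethyl}-4,6-dimethoxyphenyl)methylidene]-N-methylmethanaminium chloride (aryl iminium chloride) | C[N+](C)=Cc1c(OC)cc(OC)cc1CCc1cccc(OCc2ccccc2)c1.[Cl-] | intermediate (not isolated)
6 | 2-{2-[3-(benzyloxy)phenyl]ethyl}-4,6-dimethoxybenzaldehyde | COc1cc(OC)c(C=O)c(CCc2cccc(OCc3ccccc3)c2)c1 | intermediate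
7 | 2-{2-[3-(benzyloxy)phenyl]ethyl}-6-hydroxy-4-methoxybenzaldehyde | COc1cc(O)c(C=O)c(CCc2cccc(OCc3ccccc3)c2)c1 | intermediate
8 | 3-{2-[3-(benzyloxy)phenyl]ethyl}-2-(hydroxymethyl)-5-methoxyphenol | COc1cc(CCc2cccc(OCc3ccccc3)c2)c(CO)c(O)c1 | intermediate
9 | 4-(benzyloxy)-3-methoxybenzaldehyde (O-benzylvanillin) | COc1cc(C=O)ccc1OCc1ccccc1 | starting material
10 | bis[(pinacolato)boryl]methane | CC1(C)OB(CB2OC(C)(C)C(C)(C)O2)OC1(C)C | starting material
11 | (E)-2-{2-[4-(benzyloxy)-3-methoxyphenyl]ethenyl}-4,4,5,5-tetramethyl-1,3,2-dioxaborolane | COc1cc(/C=C/B2OC(C)(C)C(C)(C)O2)ccc1OCc1ccccc1 | intermediate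
12 | 5-{2-[3-(benzyloxy)phenyl]ethyl}-3-methoxy-6-methylidenecyclohexa-2,4-dien-1-one (o-quinone methide) | C=C1C(=O)C=C(OC)C=C1CCc1cccc(OCc2ccccc2)c1 | intermediate (not isolated)
13 | (2S,3S)-2-[4-(benzyloxy)-3-methoxyphenyl]-5-{2-[3-(benzyloxy)phenyl]ethyl}-7-methoxy-3-(4,4,5,5-tetramethyl-1,3,2-dioxaborolan-2-yl)chroman (2,3-trans; same spatial arrangement as the 2R,3S alcohol) | COc1cc(CCc2cccc(OCc3ccccc3)c2)c2c(c1)O[C@H](c1ccc(OCc3ccccc3)c(OC)c1)[C@@H](B1OC(C)(C)C(C)(C)O1)C2 | intermediate
14 | (2R,3S)-2-[4-(benzyloxy)-3-methoxyphenyl]-5-{2-[3-(benzyloxy)phenyl]ethyl}-7-methoxychroman-3-ol | COc1cc(CCc2cccc(OCc3ccccc3)c2)c2c(c1)O[C@H](c1ccc(OCc3ccccc3)c(OC)c1)[C@@H](O)C2 | intermediate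
15 | shanciol B, (2R,3S)-2-(4-hydroxy-3-methoxyphenyl)-5-[2-(3-hydroxyphenyl)ethyl]-7-methoxychroman-3-ol | COc1cc(CCc2cccc(O)c2)c2c(c1)O[C@H](c1ccc(O)c(OC)c1)[C@@H](O)C2 | target

Total step count: 9. Longest linear sequence: 8 steps (steps 1–5, 7, 8, 9 from phosphonate 1); the boronate 11 is made in one step on a side branch.

Steps most likely to fail

1. Step 7 (the new method). Three processes threaten it:
- The methide may be intercepted by the electron-rich arene of a second molecule of 8 (oligomerisation) faster than by the alkene.
- The β-boryl benzylic cation may shed boron instead of closing the ring (deborylative alkenylation).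
- The catalyst may not tell the two alkene faces apart (poor facial selectivity), because the dienophile has no hydrogen-bond donor and the methide carbon has no substituent.

The fallback uses known reactions and sets out from salicylaldehyde 7, with boronate 11 as the second component. The pinacol ester of 11 is cleaved with NaIO4/NH4OAc in acetone/water to (E)-2-[4-(benzyloxy)-3-methoxyphenyl]ethenylboronic acid F1. Condensation of 7 with F1 and catalytic dibenzylamine in dioxane at 90 °C (Petasis-type borono-Mannich addition, then loss of the amine and ring closure) should give racemic 2-[4-(benzyloxy)-3-methoxyphenyl]-5-{2-[3-(benzyloxy)phenyl]ethyl}-7-methoxy-2H-chromene F2. A copper(I)/chiral bisphosphine-catalysed protoboration (B2pin2, MeOH, NaOtBu cat., THF) is then run as a kinetic resolution. Cu–B adds syn across C3=C4 anti to the C2 aryl group with boron at C3, and the catalyst should convert the (2S) enantiomer only. The fallback comes back to the route at 13, at the price of a theoretical maximum of half the material.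

2. Step 4. Ether cleavage may not stop at the chelated methyl group: loss of the ring-B benzyl ether, or stalling at partial conversion, would erode the yield. The fallback sets out from 6 and gives up the benzyl group on purpose. Excess BCl3 (CH2Cl2, −78 → 0 °C) should remove both the chelated ortho methyl group and the benzyl group, leaving the non-chelated para methoxy group, to give 2-hydroxy-6-[2-(3-hydroxyphenyl)ethyl]-4-methoxybenzaldehyde F3. One equivalent of BnBr with KHCO3 in DMF at rt should then alkylate the free ring-B phenol in preference to the hydrogen-bonded salicylaldehyde hydroxyl, which is a poor nucleophile. The fallback comes back to the route at 7.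

3. Step 2. Diimide may disproportionate faster than it reduces the conjugated, electron-rich stilbene, so conversion can stall and leave alkene that is hard to separate from the product. The fallback sets out from 3. Ordinary hydrogenation (H2, Pd/C, EtOAc/MeOH) saturates the alkene and cleaves the benzyl ether together, giving 3-[2-(3,5-dimethoxyphenyl)ethyl]phenol F4. Re-benzylation (BnBr, K2CO3, acetone, reflux) comes back to the route at 4.

Further compounds
F1 | step 7 | (E)-2-[4-(benzyloxy)-3-methoxyphenyl]ethenylboronic acid | COc1cc(/C=C/B(O)O)ccc1OCc1ccccc1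
F2 | step 7 | rac-2-[4-(benzyloxy)-3-methoxyphenyl]-5-{2-[3-(benzyloxy)phenyl]ethyl}-7-methoxy-2H-chromene | COc1cc(CCc2cccc(OCc3ccccc3)c2)c2C=CC(Oc2c1)c1ccc(OCc2ccccc2)c(OC)c1
F3 | step 4 | 2-hydroxy-6-[2-(3-hydroxyphenyl)ethyl]-4-methoxybenzaldehyde | COc1cc(O)c(C=O)c(CCc2cccc(O)c2)c1
F4 | step 2 | 3-[2-(3,5-dimethoxyphenyl)ethyl]phenol | COc1cc(CCc2cccc(O)c2)cc(OC)c1
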